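Start from a ratio: once the isomerisation has come to equilibrium, the isomer of the product stands to target in solution as 1.7 to one.

    solid substrate ⇌ dissolved substrate, rate k1*(cs1 - [dissolved substrate]) while solid is left; crystals form when [dissolved substrate] > cs1 (cs1 = 22 mM, k1 = 0.51 min⁻¹)
    dissolved substrate + reagent → target (k2 = 0.60 L mol⁻¹ min⁻¹)
    crystals ⇌ target, rate k3*(cs3 - [target]) while solid is left; crystals form when [target] > cs3 (cs3 = 2.6 mM, k3 = 6.0 min⁻¹)
    target ⇌ isomer of the product (K4 = 1.7, k4 = 0.044 min⁻¹)
    solid substrate → decomposition product (k5 = 2.7 × 10⁻⁵ min⁻¹)
solid substrate 0.050 M; reagent 0.100 M; time 4.0 h
- what is said of target includes crystals
- solid substrate, crystals is a solid; its amount is given per volume of the solution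
- at the start none of the solid substrate is in solution
- run time (flask): 4.0 h
1. how much target and crystals together there is at 4.0 h, in percent of the solid substrate charged
2. the change that raises the amount of target and crystals together at 4.0 h, in percent of the solid substrate charged most ("none" if none brings more than 2 percentage points) (alder / elm / cedar / birch / none)
3. amount of target and crystals together at 4.0 h, in percent of the solid substrate charged, after alder
- alder: doubling the dissolution coefficient of step 1, all else as stated
- elm: doubling the amount of reagent, all else as stated
- cedar: doubling the solubility in step 3, all else as stated
- birch: doubling the dissolution coefficient of step 3, all else as stated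

Read the times from the fastest up. Crystals trade with the solution in 0.167 min, which is quicker than the isomerisation, so once crystals exist you may hold c(target) at 2.6 mM. The solution refills with dissolved substrate on a time of 1.96 min, quicker than the 11.6 min half-life of dissolved substrate against the charged reagent, so c(dissolved substrate) stays near 22 mM while solid lasts. The isomerisation relaxes, forward and back together, with a half-life of 9.92 min. Solid substrate is the limiting reagent in this flask, 0.050 M against 0.100 M, so reagent cannot fall below 50.0 mM; even there the half-life of dissolved substrate is 23.1 min, far shorter than the 4.0 h run. Decomposition, with its 18 d half-life, lies far beyond the run.

One crossing remains. Crystals stand as long as the target made exceeds what solution and isomer can hold, 7.02 mM, and the charge is more. So I carry the isomer ceiling, the equilibrium constant times the solubility of target, divided by the solid substrate charged: the share of the charge that stands as isomer once the isomerisation has reached equilibrium beside crystals, here 8.84%. That leaves me 91.2%. Dissolution, reagent and crystal exchange do not appear in the ceiling, so I expect the same after alder, elm or birch, and cedar doubles the loss. My choice is none.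

The forecast gives 91.1%, close to mine, with 91.1% after alder and none as the best change: “no change gains more than 2 points”.

The simulated flask gives 91.1%, with 91.1% after alder and none as the best change. At 4.00 h it holds 8.83% of isomer of the product beside 85.9% of crystals. Now take the neighbour flask charged with 0.12 M of solid substrate, where 73.4% stands as crystals at the end. Its ceiling is 3.68%, and the isomer of the product in that flask stands at 3.70%.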